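The numbers were set for the occasion; the run is a simulation.

A one-step world has partner meeting substrate directly, but here substrate is a resting state that must first open to intermediate, and partner decays while it waits.

all flasks: time 2.5 d

|  | substrate | partner | remark |
|---|---|---|---|
| cedar | 20 mM (fed, over 25 h) | 16.0 mM | all else is in the flask from the start; the feed brings no volume worth counting |
| ash | 20 mM | 16.0 mM (fed, over 25 h) | all else is in the flask from the start; the feed brings no volume worth counting |
| maple | 20 mM | 16.0 mM | everything together at the start |

    substrate ⇌ intermediate + leaving ligand (K1 = 2.4 × 10⁻⁴ M, k1 = 0.15 /h)
    partner + intermediate → target (k2 = 230 /M/h)
    partner → decomposed reagent (k3 = 0.062 /h)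
    intermediate → side product (k4 = 0.0093 /h)

* the flask with the highest amount of target, in percent of the substrate charged ("all alike" if they lie within 1.5 percentage points) (cedar / ash / maple / all alike)
* final target, as a percentage of the substrate charged, in cedar
* final target, as a percentage of the substrate charged, in ash
* final target, as a percentage of the substrate charged, in maple

Minutes. I opened by noting that partner has two exits, capture by intermediate and decay, and that their split follows c(intermediate). I proposed the break-even pool, the c(intermediate) at which partner goes equally to target and to decomposed reagent, which is the decay constant over the capture constant: 0.270 mM. The share reaching target is then c(intermediate)/(c(intermediate) + break-even pool).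

I then held the opening step at equilibrium and froze the pool at the moment when a third of the substrate has become target, which makes it twice the equilibrium constant, or 0.480 mM. For ash, with the pool standing ready as partner arrives, that puts target at 51.2 %.

For the other flasks I compared supply with decay at the start. Partner decays at 0.992 mM/h, maple opens substrate at 3.00 mM/h, and cedar's feed brings 0.800 mM/h, less than that decay. So I put cedar below maple.

The forecast named ash, with 31 % in cedar, 52 % in ash and 46 % in maple, and held that “Feeding the partner into the pre-formed pool of intermediate wastes the least”.

The simulation gives 31.2 % in cedar, 50.2 % in ash and 47.5 % in maple, so ash leads. With partner down to 0.47 % of its charge in ash, 0.051 % in maple and 0.013 % in cedar, target over decomposed reagent, times the break-even pool, reads the mean c(intermediate) weighted by partner: 0.460 mM in ash and 0.395 mM in maple, both above the 0.270 mM break-even, but 0.172 mM in cedar, below it. The neighbour of cedar charged with 50 mM of substrate reads 0.294 mM, above the break-even pool.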